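**Retrosynthetic overview**

1. Target ⇐ 9-O-PMB lactone. The γ-lactone (C7–O–C19) comes from an isopropenyl group on C8 (hydroboration, oxidation, lactonisation onto C7–OH); the C2/C14 acetates come from a C14–OH-directed syn reduction of a C2 ketone.
2. Ten-membered ring C1–C10 ⇐ Claisen ring expansion of an eight-membered 2-methylene oxocane (ring atoms O, C2, C1, C10, C9, C8, C7, C6) carrying an isopropenyl group (C5, C4, C16) on C6. Enabling feature: the C2 oxygen lies γ,δ to the Z-C5(Me)=C6 olefin (C2(=O)–C3H2–C4H2–C5=C6), and C6 can carry the ring ether oxygen.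
3. Oxocane ⇐ eight-membered lactone (C2 acid + C6–OH) ⇐ cyclohexene acid (ring C1, C10–C14), made by Ireland–Claisen ring contraction of a δ-lactone that sets C1 and C10.
4. δ-Lactone ⇐ (Z)-enal by allylation, methacrylate ring-closing metathesis and conjugate borylation; the C6–C10 chain with C7, C8, C9 ⇐ diacetone-D-glucose (3-ulose, two isopropenyl Grignard additions).
5. Ring order: δ-lactone → cyclohexene → eight-membered lactone/oxocane → ten-membered carbocycle → γ-lactone.

Key step: step 20

Remark: positions are numbered as in the briarane skeleton (C1 quaternary fusion carbon, C2–C9 around the large ring, C10 fusion CH, C11–C14 cyclohexene, C17/C19 lactone α-carbon/carbonyl); the step 4 addition is assumed to give the 6,7-anti carbinol, a centre that step 20 erases.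

Step 1
Reactants: 1 diacetone-D-glucose (1,2:5,6-di-O-isopropylidene-α-D-glucofuranose)
Product: 2 1,2:5,6-di-O-isopropylidene-α-D-ribo-hexofuranos-3-ulose
Conditions: Dess–Martin periodinane, NaHCO3, CH2Cl2, 0 °C → rt
Reagents that add atoms: none
Why: Dess–Martin oxidation of the only free (secondary) hydroxyl gives the 3-ulose, whose carbonyl carbon is the future C8; no stereocenter is formed.

Step 2
Reactants: 2 1,2:5,6-di-O-isopropylidene-α-D-ribo-hexofuranos-3-ulose
Product: 3 1,2:5,6-di-O-isopropylidene-3-C-isopropenyl-α-D-allofuranose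
Conditions: isopropenylmagnesium bromide, THF, −78 → 0 °C; aq. NH4Cl
Reagents that add atoms: isopropenylmagnesium bromide, C=C(C)[Mg]Br
Why: Grignard 1,2-addition should occur on the convex β-face of the cis-fused 1,2-O-isopropylidene furanose, anti to the acetonide, which sets C8 with the hydroxyl cis to the C7 and C9 oxygens (ribo/allo) as the target requires.

Step 3
Reactants: 3 1,2:5,6-di-O-isopropylidene-3-C-isopropenyl-α-D-allofuranose
Product: 4 2,3:5,6-di-O-isopropylidene-3-C-isopropenyl-β-D-allofuranose (lactol)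
Conditions: TsOH·H2O (cat.), acetone, rt
Reagents that add atoms: none
Why: Acid-catalysed acetal equilibration (trans-ketalisation) should move the anomeric acetonide onto the cis-2,3-diol, the arrangement ribo/allo-configured furanoses prefer under thermodynamic control, which frees the lactol and masks the C7 and C8 oxygens together.

Step 4
Reactants: 4 2,3:5,6-di-O-isopropylidene-3-C-isopropenyl-β-D-allofuranose (lactol)
Product: 5 open-chain C6,C9-diol (7,8-acetonide; isopropenyl on C6 and C8; terminal dioxolane masking C10)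
Conditions: isopropenylmagnesium bromide (5 equiv), THF, 0 °C → rt; aq. NH4Cl
Reagents that add atoms: isopropenylmagnesium bromide, C=C(C)[Mg]Br
Why: Grignard addition to the open hydroxy-aldehyde form of the lactol (the first equivalent deprotonates it) installs C5, C4 and C16 and should give the 6,7-anti carbinol by the chelate model; this centre is erased in step 20.

Step 5
Reactants: 5 open-chain C6,C9-diol
Product: 6 C6-O-TBS ether (C9–OH free)
Conditions: TBSCl, imidazole, DMF, 0 °C
Reagents that add atoms: tert-butyldimethylsilyl chloride, CC(C)(C)[Si](C)(C)Cl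
Why: Silyl ether formation should be selective for the less hindered allylic C6 hydroxyl, because the C9 hydroxyl is flanked by the quaternary acetonide carbon C8 and the branched dioxolane carbon.

Step 6
Reactants: 6 C6-O-TBS ether (C9–OH free)
Product: 7 C9-O-PMB C6-O-TBS bis-ether
Conditions: NaH, 4-methoxybenzyl bromide, Bu4NI (cat.), THF/DMF, 0 °C → rt
Reagents that add atoms: 4-methoxybenzyl bromide, COc1ccc(CBr)cc1
Why: Williamson etherification of the remaining alkoxide with a reactive benzylic bromide installs the C9 protecting group that is carried to the last step; no stereocenter is touched.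

Step 7
Reactants: 7 C9-O-PMB C6-O-TBS bis-ether
Product: 8 C10 aldehyde
Conditions: H5IO6, EtOAc, rt
Reagents that add atoms: none
Why: Periodic acid hydrolyses the terminal acetonide selectively and cleaves the liberated 1,2-diol (glycol cleavage) to the C10 aldehyde, while the internal tertiary acetonide and the silyl and PMB ethers should persist.

Step 8
Reactants: 8 C10 aldehyde
Product: 9 (Z)-α-methyl enoate (C10=C11; methyl ester at C12)
Conditions: (CF3CH2O)2P(O)CH(CH3)CO2CH3, KN(SiMe3)2, 18-crown-6, THF, −78 °C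
Reagents that add atoms: methyl 2-[bis(2,2,2-trifluoroethoxy)phosphoryl]propanoate, COC(=O)C(C)P(=O)(OCC(F)(F)F)OCC(F)(F)F
Why: Still–Gennari olefination under dissociating conditions should give the Z-trisubstituted enoate, placing C9 cis to C12 as the boat transition state of step 16 demands.

Step 9
Reactants: 9 (Z)-α-methyl enoate
Product: 10 (Z)-allylic alcohol (primary C12–OH)
Conditions: iBu2AlH, CH2Cl2, −78 °C; aq. KNaC4H4O6
Reagents that add atoms: none
Why: 1,2-Reduction of the conjugated ester by the aluminium hydride gives the allylic alcohol with retention of the Z geometry.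

Step 10
Reactants: 10 (Z)-allylic alcohol
Product: 11 (Z)-enal
Conditions: Dess–Martin periodinane, NaHCO3, CH2Cl2, 0 °C
Reagents that add atoms: none
Why: Buffered Dess–Martin oxidation of the allylic alcohol should give the enal without Z to E isomerisation.

Step 11
Reactants: 11 (Z)-enal
Product: 13 (12R)-homoallylic alcohol, via diisopinocampheylborinate 12 (not isolated)
Conditions: (+)-B-allyldiisopinocampheylborane, Et2O, −78 °C; then NaOH, H2O2, 0 °C
Reagents that add atoms: (+)-B-allyldiisopinocampheylborane, C=CCB([C@H]1C[C@H]2C[C@H](C2(C)C)[C@@H]1C)[C@H]1C[C@H]2C[C@H](C2(C)C)[C@@H]1C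
Why: Brown allylation through a Zimmerman–Traxler chair is reagent-controlled; the reagent enantiomer is the one chosen to give the (12R) carbinol, and C13 plus the vinyl group needed for ring closure are added.

Step 12
Reactants: 13 (12R)-homoallylic alcohol
Product: 14 methacrylate ester
Conditions: methacryloyl chloride, Et3N, DMAP (cat.), CH2Cl2, 0 °C
Reagents that add atoms: methacryloyl chloride, C=C(C)C(=O)Cl
Why: Acylation of the secondary alcohol brings in C1, C2 and C15 as the ester that will become the lactone.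

Step 13
Reactants: 14 methacrylate ester
Product: 15 α-methyl-α,β-unsaturated δ-lactone
Conditions: second-generation Grubbs catalyst RuCl2(=CHPh)(PCy3)(H2IMes) (5 mol %), toluene, 80 °C
Reagents that add atoms: none
Why: Ring-closing metathesis between the terminal vinyl group and the methacrylate closes the six-membered lactone (C1=C14), while the hindered isopropenyl groups and the trisubstituted olefin should stay out of the metathesis.

Step 14
Reactants: 15 α-methyl-α,β-unsaturated δ-lactone
Product: 17 4,6-trans β-hydroxy δ-lactone (C14–OH; C1 epimers), via pinacol boronate 16 (not isolated)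
Conditions: B2pin2, CuCl (cat.), Xantphos (cat.), NaOtBu (cat.), MeOH, THF, rt; then NaBO3·4H2O, THF/H2O
Reagents that add atoms: bis(pinacolato)diboron, CC1(C)OB(OC1(C)C)B1OC(C)(C)C(C)(C)O1; sodium perborate, [Na+].[O-]OB=O
Why: Copper-catalysed conjugate borylation should add boron to C14 anti to the C12 substituent, and stereoretentive perborate oxidation then gives C14–O trans to the alkenyl group, which is the target configuration at C14.

Step 15
Reactants: 17 4,6-trans β-hydroxy δ-lactone
Product: 18 C14-O-TIPS δ-lactone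
Conditions: TIPSOTf, 2,6-lutidine, CH2Cl2, 0 °C
Reagents that add atoms: triisopropylsilyl triflate, CC(C)[Si](C(C)C)(C(C)C)OS(=O)(=O)C(F)(F)F
Why: Silyl ether formation protects C14–OH with a group that outlasts the later TBS removal.

Step 16
Reactants: 18 C14-O-TIPS δ-lactone
Product: 21 cyclohexene carboxylic acid (C2 acid; C14-OTIPS; C9-OPMB; C6-OTBS), via silyl ketene acetal 19 (not isolated), via trimethylsilyl ester 20 (not isolated)
Conditions: LiN(iPr)2, Me3SiCl/Et3N, THF, −78 °C; then toluene, 105 °C; then 1 M HCl, THF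
Reagents that add atoms: chlorotrimethylsilane (atoms remain only in 19 and 20), C[Si](C)(C)Cl
Why: Ireland–Claisen rearrangement of the lactone silyl ketene acetal must pass through a boat transition state and contracts the lactone to the cyclohexene; C1–C10 forms on the lactone face that carries the alkenyl group, so the trans-4,6 lactone puts the C15 methyl trans to C14–O, the Z olefin puts C9 cis to that methyl, and C11=C12 appears in place.

Step 17
Reactants: 21 cyclohexene carboxylic acid
Product: 22 hydroxy acid (C6–OH free)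
Conditions: HF·pyridine, pyridine, THF, 0 °C
Reagents that add atoms: none
Why: Fluoride-mediated desilylation should remove the less hindered allylic TBS ether while the neopentyl-type TIPS ether survives.

Step 18
Reactants: 22 hydroxy acid
Product: 23 eight-membered lactone (ring O, C2, C1, C10, C9, C8, C7, C6)
Conditions: 2-methyl-6-nitrobenzoic anhydride, DMAP, CH2Cl2 (1 mM, slow addition), rt
Reagents that add atoms: none
Why: Shiina macrolactonisation (mixed anhydride, nucleophilic catalysis, high dilution) joins the C2 acid to the only free hydroxyl; the trans-disposed cyclohexene substituents and the cis-fused acetonide pre-organise the seco acid for the medium ring.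

Step 19
Reactants: 23 eight-membered lactone
Product: 24 eight-membered exocyclic enol ether (2-methylene oxocane; C2=C3H2)
Conditions: Cp2TiMe2, toluene, 70 °C, dark
Reagents that add atoms: dimethyltitanocene, [CH3-].[CH3-].[Ti+4].c1cc[cH-]c1.c1cc[cH-]c1
Why: Petasis methylenation (titanium carbene olefination) converts the lactone carbonyl, the only carbonyl group in the molecule, into the vinyl ether and adds C3.

Step 20
Reactants: 24 eight-membered exocyclic enol ether
Product: 25 ten-membered C2 ketone (5Z)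
Conditions: toluene, Et3N (trace), 140 °C, sealed silylated vessel
Reagents that add atoms: none
Why: Heating triggers a concerted [3,3]-sigmatropic (Claisen) rearrangement of the embedded allyl vinyl ether C3=C2–O–C6–C5=C4: the C3–C4 bond forms as O–C6 breaks, C2 becomes the ketone and C5=C6 appears, so the eight-membered oxacycle (O, C2, C1, C10, C9, C8, C7, C6) is enlarged by two atoms to the carbocycle C1–C10. The closest known reaction type is the Claisen ring expansion of 2-methylene-6-vinyltetrahydropyrans to cyclooct-4-enones, used here one ring-size pair higher. No ring is closed by cyclisation; the carbocycle arises by ring enlargement through a six-centre chair-like array, suprafacial on both three-atom fragments. No new sp3 stereocenter is formed; the only stereogenic element created is the C5=C6 double bond, whose Z geometry follows from the five-carbon tether C7–C8–C9–C10–C1, which can span the array only with C7 pseudo-axial on C6. The step needs the [3,3] shift to win over C6–O heterolysis and the [1,3] shift, and Z to win over E; neutral base-buffered thermal conditions, the absence of any other carbonyl or Lewis acid, and the ring constraint are expected to secure both, and the C6 configuration is irrelevant because C6 becomes sp2.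

Step 21
Reactants: 25 ten-membered C2 ketone (5Z)
Product: 26 β-hydroxy ketone (C14–OH)
Conditions: HF·pyridine, THF, rt
Reagents that add atoms: none
Why: Fluoride cleavage of the TIPS ether under mildly acidic conditions avoids retro-aldol cleavage of the β-hydroxy ketone and frees the hydroxyl that directs the next step.

Step 22
Reactants: 26 β-hydroxy ketone
Product: 28 2,14-diol, via diethylboryl chelate 27 (not isolated)
Conditions: Et2BOMe, THF/MeOH (4:1), −78 °C; then NaBH4, −78 → −40 °C; MeOH work-up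
Reagents that add atoms: methoxydiethylborane (atoms remain only in 27), CCB(CC)OC
Why: Narasaka–Prasad reduction: the boron chelate between C14–OH and the C2 carbonyl directs external hydride to give the 1,3-syn diol, which sets C2 as in the target.

Step 23
Reactants: 28 2,14-diol
Product: 29 2,14-diacetate
Conditions: Ac2O, pyridine, DMAP (cat.), CH2Cl2, rt
Reagents that add atoms: acetic anhydride, CC(=O)OC(C)=O
Why: Acetylation of the two free secondary alcohols installs both acetates of the target while C9 stays blocked as the PMB ether and C7/C8 as the acetonide.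

Step 24
Reactants: 29 2,14-diacetate
Product: 31 primary alcohol (C19–OH; C17 epimers), via B-alkyl-9-BBN adduct 30 (not isolated)
Conditions: 9-BBN, THF, 50 °C; then NaBO3·4H2O, THF/H2O, rt
Reagents that add atoms: 9-borabicyclo[3.3.1]nonane (atoms remain only in 30), [H]B1C2CCCC1CCC2; sodium perborate, [Na+].[O-]OB=O
Why: Hydroboration–oxidation with the bulky borane should be selective for the 1,1-disubstituted C17=C19 olefin over the two trisubstituted ring olefins and gives the anti-Markovnikov alcohol; C17 is formed without reliable control and is set in step 27, and perborate spares the acetates.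

Step 25
Reactants: 31 primary alcohol (C17 epimers)
Product: 32 C19 carboxylic acid (C17 epimers)
Conditions: TEMPO (cat.), PhI(OAc)2, MeCN/H2O, rt
Reagents that add atoms: water, O
Why: Oxoammonium (TEMPO) oxidation in aqueous acetonitrile takes the primary alcohol through the aldehyde hydrate to the acid, and the remaining oxygens are all protected.

Step 26
Reactants: 32 C19 carboxylic acid
Product: 34 9-O-PMB lactone (C17 epimers), via dihydroxy acid 33 (not isolated)
Conditions: AcOH/H2O (4:1), 45 °C
Reagents that add atoms: none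
Why: Acidic acetonide hydrolysis releases the C7/C8 diol, and the γ-hydroxy acid lactonises onto the secondary C7–OH to form the five-membered lactone; C9 cannot compete because it is still a PMB ether.

Step 27
Reactants: 34 9-O-PMB lactone (C17 epimers)
Product: 35 9-O-PMB derivative of the target (17R)
Conditions: DBU, toluene, rt
Reagents that add atoms: none
Why: Base-mediated epimerisation (enolisation and reprotonation α to the lactone carbonyl) should converge on the more stable epimer, in which the C18 methyl is trans to the large ring carbon C9 and cis to C8–OH, as in the target.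

Step 28
Reactants: 35 9-O-PMB derivative of the target (17R)
Product: 36 target
Conditions: DDQ, CH2Cl2/pH 7 buffer, 0 °C
Reagents that add atoms: none
Why: Oxidative cleavage of the PMB ether in wet dichloromethane frees C9–OH without touching acetates, lactone, tertiary alcohol or olefins.

**Compound list**

1 | diacetone-D-glucose (1,2:5,6-di-O-isopropylidene-α-D-glucofuranose) | CC1(C)OC[C@@H](O1)[C@H]1O[C@@H]2OC(C)(C)O[C@@H]2[C@H]1O | starting material
2 | 1,2:5,6-di-O-isopropylidene-α-D-ribo-hexofuranos-3-ulose | CC1(C)OC[C@@H](O1)[C@H]1O[C@@H]2OC(C)(C)O[C@@H]2C1=O | intermediate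
3 | 1,2:5,6-di-O-isopropylidene-3-C-isopropenyl-α-D-allofuranose | CC1(C)OC[C@@H](O1)[C@H]1O[C@@H]2OC(C)(C)O[C@@H]2[C@@]1(O)C(C)=C | intermediate
4 | 2,3:5,6-di-O-isopropylidene-3-C-isopropenyl-β-D-allofuranose (lactol) | O[C@@H]1O[C@H]([C@H]2COC(C)(C)O2)[C@@]3(C(C)=C)OC(C)(C)O[C@@H]13 | intermediate
5 | open-chain C6,C9-diol (7,8-acetonide; isopropenyl on C6 and C8; terminal dioxolane) | CC1(C)OC[C@@H](O1)[C@@H](O)[C@@]2(C(C)=C)OC(C)(C)O[C@H]2[C@@H](O)C(C)=C | intermediate
6 | C6-O-TBS ether (C9–OH free) | CC1(C)OC[C@@H](O1)[C@@H](O)[C@@]2(C(C)=C)OC(C)(C)O[C@H]2[C@@H](O[Si](C)(C)C(C)(C)C)C(C)=C | intermediate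
7 | C9-O-PMB C6-O-TBS bis-ether | CC1(C)OC[C@@H](O1)[C@@H](OCc1ccc(OC)cc1)[C@@]2(C(C)=C)OC(C)(C)O[C@H]2[C@@H](O[Si](C)(C)C(C)(C)C)C(C)=C | intermediate
8 | C10 aldehyde | O=C[C@@H](OCc1ccc(OC)cc1)[C@@]2(C(C)=C)OC(C)(C)O[C@H]2[C@@H](O[Si](C)(C)C(C)(C)C)C(C)=C | intermediate
9 | (Z)-α-methyl enoate | COC(=O)/C(C)=C\[C@@H](OCc1ccc(OC)cc1)[C@@]2(C(C)=C)OC(C)(C)O[C@H]2[C@@H](O[Si](C)(C)C(C)(C)C)C(C)=C | intermediate
10 | (Z)-allylic alcohol | OC/C(C)=C\[C@@H](OCc1ccc(OC)cc1)[C@@]2(C(C)=C)OC(C)(C)O[C@H]2[C@@H](O[Si](C)(C)C(C)(C)C)C(C)=C | intermediate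
11 | (Z)-enal | O=C/C(C)=C\[C@@H](OCc1ccc(OC)cc1)[C@@]2(C(C)=C)OC(C)(C)O[C@H]2[C@@H](O[Si](C)(C)C(C)(C)C)C(C)=C | intermediate
12 | diisopinocampheylborinate of 13 | C=CC[C@@H](OB([C@H]1C[C@H]2C[C@H](C2(C)C)[C@@H]1C)[C@H]1C[C@H]2C[C@H](C2(C)C)[C@@H]1C)/C(C)=C\[C@@H](OCc1ccc(OC)cc1)[C@@]2(C(C)=C)OC(C)(C)O[C@H]2[C@@H](O[Si](C)(C)C(C)(C)C)C(C)=C | intermediate
13 | (12R)-homoallylic alcohol | C=CC[C@@H](O)/C(C)=C\[C@@H](OCc1ccc(OC)cc1)[C@@]2(C(C)=C)OC(C)(C)O[C@H]2[C@@H](O[Si](C)(C)C(C)(C)C)C(C)=C | intermediate
14 | methacrylate ester | C=CC[C@@H](OC(=O)C(C)=C)/C(C)=C\[C@@H](OCc1ccc(OC)cc1)[C@@]2(C(C)=C)OC(C)(C)O[C@H]2[C@@H](O[Si](C)(C)C(C)(C)C)C(C)=C | intermediate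
15 | α-methyl-α,β-unsaturated δ-lactone | CC3=CC[C@H](/C(C)=C\[C@@H](OCc1ccc(OC)cc1)[C@@]2(C(C)=C)OC(C)(C)O[C@H]2[C@@H](O[Si](C)(C)C(C)(C)C)C(C)=C)OC3=O | intermediate
16 | pinacol boronate at C14 (C1 epimers) | CC3[C@@H](B4OC(C)(C)C(C)(C)O4)C[C@H](/C(C)=C\[C@@H](OCc1ccc(OC)cc1)[C@@]2(C(C)=C)OC(C)(C)O[C@H]2[C@@H](O[Si](C)(C)C(C)(C)C)C(C)=C)OC3=O | intermediate
17 | 4,6-trans β-hydroxy δ-lactone (C1 epimers) | CC3[C@@H](O)C[C@H](/C(C)=C\[C@@H](OCc1ccc(OC)cc1)[C@@]2(C(C)=C)OC(C)(C)O[C@H]2[C@@H](O[Si](C)(C)C(C)(C)C)C(C)=C)OC3=O | intermediate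
18 | C14-O-TIPS δ-lactone (C1 epimers) | CC3[C@@H](O[Si](C(C)C)(C(C)C)C(C)C)C[C@H](/C(C)=C\[C@@H](OCc1ccc(OC)cc1)[C@@]2(C(C)=C)OC(C)(C)O[C@H]2[C@@H](O[Si](C)(C)C(C)(C)C)C(C)=C)OC3=O | intermediate
19 | trimethylsilyl ketene acetal of 18 | CC3=C(O[Si](C)(C)C)O[C@@H](/C(C)=C\[C@@H](OCc1ccc(OC)cc1)[C@@]2(C(C)=C)OC(C)(C)O[C@H]2[C@@H](O[Si](C)(C)C(C)(C)C)C(C)=C)C[C@@H]3O[Si](C(C)C)(C(C)C)C(C)C | intermediate
20 | trimethylsilyl ester of 21 | CC(C)[Si](C(C)C)(C(C)C)O[C@H]1CC=C(C)[C@H]([C@@H](OCc2ccc(OC)cc2)[C@@]3(C(C)=C)OC(C)(C)O[C@H]3[C@@H](O[Si](C)(C)C(C)(C)C)C(C)=C)[C@@]1(C)C(=O)O[Si](C)(C)C | intermediate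
21 | cyclohexene carboxylic acid (C14-OTIPS; C9-OPMB; C6-OTBS) | CC(C)[Si](C(C)C)(C(C)C)O[C@H]1CC=C(C)[C@H]([C@@H](OCc2ccc(OC)cc2)[C@@]3(C(C)=C)OC(C)(C)O[C@H]3[C@@H](O[Si](C)(C)C(C)(C)C)C(C)=C)[C@@]1(C)C(O)=O | intermediate
22 | hydroxy acid (C6–OH free) | CC(C)[Si](C(C)C)(C(C)C)O[C@H]1CC=C(C)[C@H]([C@@H](OCc2ccc(OC)cc2)[C@@]3(C(C)=C)OC(C)(C)O[C@H]3[C@@H](O)C(C)=C)[C@@]1(C)C(O)=O | intermediate
23 | eight-membered lactone | CC(C)[Si](C(C)C)(C(C)C)O[C@H]1CC=C(C)[C@@H]2[C@@H](OCc4ccc(OC)cc4)[C@@]3(C(C)=C)OC(C)(C)O[C@H]3[C@H](C(C)=C)OC(=O)[C@@]12C | intermediate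
24 | eight-membered exocyclic enol ether (2-methylene oxocane) | CC(C)[Si](C(C)C)(C(C)C)O[C@H]1CC=C(C)[C@@H]2[C@@H](OCc4ccc(OC)cc4)[C@@]3(C(C)=C)OC(C)(C)O[C@H]3[C@H](C(C)=C)OC(=C)[C@@]12C | intermediate
25 | ten-membered C2 ketone (5Z) | CC(C)[Si](C(C)C)(C(C)C)O[C@H]1CC=C(C)[C@@H]2[C@@H](OCc4ccc(OC)cc4)[C@@]3(C(C)=C)OC(C)(C)O[C@H]3/C=C(/C)CCC(=O)[C@@]12C | intermediate
26 | β-hydroxy ketone (C14–OH) | O[C@H]1CC=C(C)[C@@H]2[C@@H](OCc4ccc(OC)cc4)[C@@]3(C(C)=C)OC(C)(C)O[C@H]3/C=C(/C)CCC(=O)[C@@]12C | intermediate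
27 | C14-O-diethylboryl chelate of 26 | CCB(CC)O[C@H]1CC=C(C)[C@@H]2[C@@H](OCc4ccc(OC)cc4)[C@@]3(C(C)=C)OC(C)(C)O[C@H]3/C=C(/C)CCC(=O)[C@@]12C | intermediate
28 | 2,14-diol | O[C@H]1CC=C(C)[C@@H]2[C@@H](OCc4ccc(OC)cc4)[C@@]3(C(C)=C)OC(C)(C)O[C@H]3/C=C(/C)CC[C@@H](O)[C@@]12C | intermediate
29 | 2,14-diacetate | CC(=O)O[C@H]1CC=C(C)[C@@H]2[C@@H](OCc4ccc(OC)cc4)[C@@]3(C(C)=C)OC(C)(C)O[C@H]3/C=C(/C)CC[C@@H](OC(C)=O)[C@@]12C | intermediate
30 | B-alkyl-9-BBN adduct (boron on C19; C17 epimers) | CC(=O)O[C@H]1CC=C(C)[C@@H]2[C@@H](OCc4ccc(OC)cc4)[C@@]3(C(C)CB5C6CCCC5CCC6)OC(C)(C)O[C@H]3/C=C(/C)CC[C@@H](OC(C)=O)[C@@]12C | intermediate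
31 | primary alcohol (C19–OH; C17 epimers) | CC(=O)O[C@H]1CC=C(C)[C@@H]2[C@@H](OCc4ccc(OC)cc4)[C@@]3(C(C)CO)OC(C)(C)O[C@H]3/C=C(/C)CC[C@@H](OC(C)=O)[C@@]12C | intermediate
32 | C19 carboxylic acid (C17 epimers) | CC(=O)O[C@H]1CC=C(C)[C@@H]2[C@@H](OCc4ccc(OC)cc4)[C@@]3(C(C)C(O)=O)OC(C)(C)O[C@H]3/C=C(/C)CC[C@@H](OC(C)=O)[C@@]12C | intermediate
33 | 7,8-dihydroxy acid (C17 epimers) | CC(=O)O[C@H]1CC=C(C)[C@@H]2[C@@H](OCc4ccc(OC)cc4)[C@@](C(C)C(O)=O)(O)[C@@H](O)/C=C(/C)CC[C@@H](OC(C)=O)[C@@]12C | intermediate
34 | 9-O-PMB lactone (C17 epimers) | CC(=O)O[C@H]1CC=C(C)[C@@H]2[C@@H](OCc4ccc(OC)cc4)[C@@]3(O)[C@H](/C=C(/C)CC[C@@H](OC(C)=O)[C@@]12C)OC(=O)C3C | intermediate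
35 | 9-O-PMB derivative of the target (17R) | CC(=O)O[C@H]1CC=C(C)[C@@H]2[C@@H](OCc4ccc(OC)cc4)[C@@]3(O)[C@H](/C=C(/C)CC[C@@H](OC(C)=O)[C@@]12C)OC(=O)[C@@H]3C | intermediate
36 | target | CC(=O)O[C@H]1CC=C(C)[C@@H]2[C@@H](O)[C@@]3(O)[C@H](/C=C(/C)CC[C@@H](OC(C)=O)[C@@]12C)OC(=O)[C@@H]3C | target

Total step count: 28. Longest linear sequence: 28 steps (1 → 36).

**Steps most likely to fail**

Step 20 (key ring expansion). The thermal shift may lose to heterolysis of the allylic C6–O bond, may pass through the alternative transition-state geometry that gives the E-olefin, or may not go to completion below the temperature the protecting groups tolerate. The fallback sets out from enol ether 24 and changes the activation mode rather than the temperature: triisobutylaluminium (iBu3Al, CH2Cl2, −78 → 0 °C) binds the enol-ether oxygen, so the rearrangement runs as a charge-accelerated Claisen far below the thermal threshold, and the resulting ketone–aluminium complex is reduced in the same flask by β-hydride transfer to the ten-membered C2 alcohol F1 (C2 configuration uncontrolled). Dess–Martin oxidation of F1 returns to ketone 25. The acetonide is the group to watch under the Lewis acid.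

Step 18 (eight-membered lactonisation). The neopentyl carboxyl may be acylated too slowly, so oligomerisation or acyl transfer from the wrong carbonyl of the mixed anhydride could take over. The fallback sets out from hydroxy acid 22 and activates the alcohol instead of the acid: Mitsunobu lactonisation (PPh3, diisopropyl azodicarboxylate, toluene, high dilution) closes the ring by carboxylate displacement at C6 with inversion, giving the 6-epi lactone F2. Petasis methylenation as in step 19 gives the 6-epi enol ether F3, and the thermal Claisen of step 20 brings F3 back to ketone 25, because C6 becomes sp2 and its configuration is lost.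

Step 16 (lactone-enolate Claisen). The lactone enolate may expel the β-silyloxy group, or the congested boat transition state with the Z-olefin may not be reached.

**Further compounds**

F1 | step 20 | ten-membered C2 alcohol (C2 epimers) | CC(C)[Si](C(C)C)(C(C)C)O[C@H]1CC=C(C)[C@@H]2[C@@H](OCc4ccc(OC)cc4)[C@@]3(C(C)=C)OC(C)(C)O[C@H]3/C=C(/C)CCC(O)[C@@]12C
F2 | step 18 | 6-epi eight-membered lactone | CC(C)[Si](C(C)C)(C(C)C)O[C@H]1CC=C(C)[C@@H]2[C@@H](OCc4ccc(OC)cc4)[C@@]3(C(C)=C)OC(C)(C)O[C@H]3[C@@H](C(C)=C)OC(=O)[C@@]12C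
F3 | step 18 | 6-epi eight-membered enol ether | CC(C)[Si](C(C)C)(C(C)C)O[C@H]1CC=C(C)[C@@H]2[C@@H](OCc4ccc(OC)cc4)[C@@]3(C(C)=C)OC(C)(C)O[C@H]3[C@@H](C(C)=C)OC(=C)[C@@]12C
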